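**Retrosynthetic overview**

1. The exocyclic methylene is traced back to a ketone (methylenation), and the bond from C-1 of the hydrindane to that carbonyl is cut: enol triflate 21 of trans-hydrindanone 19 plus lactone aldehyde 13 (Nozaki–Hiyama–Kishi coupling, oxidation, face-selective hydrogenation).
2. Aldehyde 13: ring C and the three contiguous side-chain stereocentres come from an (R)-malate unit and (E)-but-2-ene-1,4-diol through a chelate-controlled dianionic ester-enolate Claisen rearrangement, then reduction and lactonisation.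
3. Hydrindanone 19: ring A is bought as 2-methylcyclopent-2-enone; asymmetric conjugate addition of an isopropenyl group and trans allylation set C-3a and C-7a; ring B is closed at the C-4–C-5 bond by a hydrogen-atom-transfer radical cyclisation.
4. Enabling feature: C-4 of ring B is a quaternary carbon carrying two methyl groups next to ring-fusion carbon C-3a, so it can be generated as a tertiary radical from an isopropenyl group; the trans C-3a/C-7a side arms on ring A make 5-exo closure a strained trans-bicyclo[3.3.0]octane, which leaves 6-endo closure to the trans-hydrindane.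
5. Order of ring formation: ring C (step 5), ring A (purchased), ring B last (step 9); no ring is formed after step 9.

Key step: step 9

Remark: locants C-1 to C-7a are those of the octahydro-1H-indene core (C-1 bears the side chain, C-3a and C-7a are the ring-fusion carbons, C-4 carries the two methyl groups); ring A is the cyclopentane, ring B the cyclohexane, ring C the lactone; compounds 1, 3, 14, 15 and 16 are taken as commercial.

**Route**

Step 1
Reactants: 1 (2E)-but-2-ene-1,4-diol
Product: 2 (2E)-4-[(tert-butyldiphenylsilyl)oxy]but-2-en-1-ol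
Conditions: TBDPSCl (1.0 equiv), imidazole (2 equiv), 1 (4 equiv), THF/DMF, 0 °C → rt
Reagents that add atoms: tert-butyl(chloro)diphenylsilane, CC(C)(C)[Si](Cl)(c1ccccc1)c1ccccc1
Why: Silyl ether formation on a symmetrical diol used in excess should give mainly the mono-ether; no stereocentre is involved.

Step 2
Reactants: 2 (2E)-4-[(tert-butyldiphenylsilyl)oxy]but-2-en-1-ol, 3 2-[(4R)-2,2-dimethyl-5-oxo-1,3-dioxolan-4-yl]acetic acid
Product: 4 (2E)-4-[(tert-butyldiphenylsilyl)oxy]but-2-en-1-yl 2-[(4R)-2,2-dimethyl-5-oxo-1,3-dioxolan-4-yl]acetate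
Conditions: DCC (1.1 equiv), DMAP (0.1 equiv), CH2Cl2, 0 °C → rt
Reagents that add atoms: none
Why: Steglich esterification joins the free carboxylic acid to the primary allylic alcohol while the dioxolanone keeps the α-hydroxy acid masked and the (R) centre untouched.

Step 3
Reactants: 4 (2E)-4-[(tert-butyldiphenylsilyl)oxy]but-2-en-1-yl 2-[(4R)-2,2-dimethyl-5-oxo-1,3-dioxolan-4-yl]acetate
Product: 5 4-{(2E)-4-[(tert-butyldiphenylsilyl)oxy]but-2-en-1-yl} 1-methyl (2R)-2-hydroxybutanedioate
Conditions: MeOH, camphorsulfonic acid (0.1 equiv), rt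
Reagents that add atoms: methanol, CO
Why: Acid-catalysed alcoholysis (transesterification) of the activated dioxolanone should release acetone and give the methyl α-hydroxy ester with the free hydroxyl needed for chelation, without exchange of the allylic ester or loss of the silyl ether.

Step 4
Reactants: 5 4-{(2E)-4-[(tert-butyldiphenylsilyl)oxy]but-2-en-1-yl} 1-methyl (2R)-2-hydroxybutanedioate
Product: 7 (2S,3S)-3-{[(tert-butyldiphenylsilyl)oxy]methyl}-2-[(1R)-1-hydroxy-2-methoxy-2-oxoethyl]pent-4-enoic acid, via dilithium enolate alkoxide 6 (not isolated)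
Conditions: LiN(iPr)2 (LDA, 2.3 equiv), THF, −78 °C → rt; then 1 M HCl
Reagents that add atoms: none
Why: Chelate-controlled dianionic ester-enolate Claisen rearrangement (Ireland–Claisen type): the lithium-bridged (Z)-enolate 6 should rearrange through a chair transition state on the face anti to the CO2Me group of the malate centre (the sense of Fráter–Seebach alkylations), which sets C-2, while the (E)-alkene places the silyloxymethyl group equatorial and sets C-3, so all three contiguous stereocentres derive from the one malate centre.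

Step 5
Reactants: 7 (2S,3S)-3-{[(tert-butyldiphenylsilyl)oxy]methyl}-2-[(1R)-1-hydroxy-2-methoxy-2-oxoethyl]pent-4-enoic acid
Product: 10 (3R,4R)-4-{(2S)-1-[(tert-butyldiphenylsilyl)oxy]but-3-en-2-yl}-3-hydroxyoxolan-2-one, via mixed carbonic anhydride 8 (not isolated), via hydroxy ester 9 (not isolated)
Conditions: i-BuOCOCl, N-methylmorpholine, THF, −15 °C; NaBH4, H2O, 0 °C; then camphorsulfonic acid (cat.), CH2Cl2, rt
Reagents that add atoms: none
Why: Mixed-anhydride activation and NaBH4 reduction should reduce only the carboxylic acid (methyl ester and alkene untouched), and acid-catalysed lactonisation of the γ-hydroxy ester then closes ring C with hydroxyl and side chain cis, both stereocentres being carried over unchanged.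

Step 6
Reactants: 10 (3R,4R)-4-{(2S)-1-[(tert-butyldiphenylsilyl)oxy]but-3-en-2-yl}-3-hydroxyoxolan-2-one
Product: 11 (3R,4R)-3-[(tert-butyldimethylsilyl)oxy]-4-{(2S)-1-[(tert-butyldiphenylsilyl)oxy]but-3-en-2-yl}oxolan-2-one
Conditions: TBSOTf (1.3 equiv), 2,6-lutidine, CH2Cl2, −78 → 0 °C
Reagents that add atoms: tert-butyldimethylsilyl trifluoromethanesulfonate, CC(C)(C)[Si](C)(C)OS(=O)(=O)C(F)(F)F
Why: Silyl ether formation with a silyl triflate and a hindered pyridine base protects the secondary hydroxyl, which must survive the later oxidation; no stereocentre is touched.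

Step 7
Reactants: 11 (3R,4R)-3-[(tert-butyldimethylsilyl)oxy]-4-{(2S)-1-[(tert-butyldiphenylsilyl)oxy]but-3-en-2-yl}oxolan-2-one
Product: 13 (2S)-2-{(3R,4R)-4-[(tert-butyldimethylsilyl)oxy]-5-oxooxolan-3-yl}-3-[(tert-butyldiphenylsilyl)oxy]propanal, via secondary ozonide 12 (not isolated)
Conditions: O3, CH2Cl2, −78 °C; then PPh3, −78 °C → rt
Reagents that add atoms: ozone, [O-][O+]=O
Why: Ozonolysis with reductive work-up cleaves the only C=C bond to the aldehyde under neutral conditions that should preserve the adjacent stereocentre.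

Step 8
Reactants: 14 2-methylcyclopent-2-en-1-one, 15 isopropenylmagnesium bromide, 16 allyl iodide
Product: 18 (2S,3S)-2-methyl-2-(prop-2-en-1-yl)-3-(prop-1-en-2-yl)cyclopentan-1-one, via bromomagnesium enolate 17 (not isolated)
Conditions: Cu(OTf)2 (3 mol %), chiral hydroxyalkyl-imidazolinium salt (NHC precursor, enantiomer giving the 3S adduct, 4 mol %), Et2O, −30 °C; then 16, DMPU, −30 °C → rt
Reagents that add atoms: none
Why: Copper-catalysed asymmetric conjugate addition of a Grignard reagent to an α-substituted cyclic enone with enolate trapping: the chiral NHC–copper catalyst sets C-3, and allyl iodide attacks the enolate face trans to the new isopropenyl group, which sets the quaternary C-2.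

Step 9
Reactants: 18 (2S,3S)-2-methyl-2-(prop-2-en-1-yl)-3-(prop-1-en-2-yl)cyclopentan-1-one
Product: 19 (3aS,7aS)-4,4,7a-trimethyloctahydro-1H-inden-1-one
Conditions: Fe(acac)3 (2.5 equiv), PhSiH3 (3 equiv, added over 6 h), EtOH/ethylene glycol 5:1, 0.01 M, 60 °C, argon
Reagents that add atoms: none
Why: Proposed new method: a trivalent iron hydride formed from Fe(acac)3 and PhSiH3 transfers a hydrogen atom to the CH2 terminus of the 1,1-disubstituted isopropenyl group (Markovnikov), the resulting tertiary radical at C-4 adds to the terminal carbon of the allyl group on C-7a and forms the C-4–C-5 bond, and the secondary C-6 radical is reduced by a second hydrogen atom. The closest known reaction types are the iron/silane hydrogen-atom-transfer reductive olefin coupling (Giese type, including intramolecular 6-endo cases with acrylate acceptors) and hydrogen-atom-transfer-initiated reductive 5-exo cyclisations of dienes; 6-endo closure onto an unactivated terminal alkene is the new element. Ring B closes 6-endo-trig through a chair transition state in which C-3a and C-7a carry the forming ring diequatorially, which gives the trans-hydrindane. No new stereocentre is formed (C-4 bears two methyl groups, C-5 and C-6 are CH2 groups); the trans ring fusion is that of C-3a and C-7a set in step 8. The step needs hydrogen-atom transfer at the isopropenyl and not the allyl group (tertiary versus secondary radical), and 6-endo closure in preference to 5-exo closure, 1,5-hydrogen shift and early reduction: the trans side arms on ring A make the 5-exo product a strained trans-bicyclo[3.3.0]octanone and keep the allylic hydrogens out of reach, the quaternary C-7a speeds closure (Thorpe–Ingold effect), and high dilution with slow silane addition in a medium without a fast hydrogen donor should keep the radical alive long enough.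

Step 10
Reactants: 19 (3aS,7aS)-4,4,7a-trimethyloctahydro-1H-inden-1-one
Product: 21 (3aS,7aS)-4,4,7a-trimethyl-3a,4,5,6,7,7a-hexahydro-3H-inden-1-yl trifluoromethanesulfonate, via potassium enolate 20 (not isolated)
Conditions: KN(SiMe3)2 (KHMDS, 1.2 equiv), THF, −78 °C; PhNTf2 (1.2 equiv), −78 → 0 °C
Reagents that add atoms: N-phenylbis(trifluoromethanesulfonimide), O=S(=O)(N(c1ccccc1)S(=O)(=O)C(F)(F)F)C(F)(F)F
Why: Enolate formation at the only enolisable α-carbon (C-2) and O-sulfonylation give the enol triflate (vinyl triflate synthesis); no stereocentre is touched.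

Step 11
Reactants: 21 (3aS,7aS)-4,4,7a-trimethyl-3a,4,5,6,7,7a-hexahydro-3H-inden-1-yl trifluoromethanesulfonate, 13 (2S)-2-{(3R,4R)-4-[(tert-butyldimethylsilyl)oxy]-5-oxooxolan-3-yl}-3-[(tert-butyldiphenylsilyl)oxy]propanal
Product: 23 (3R,4R)-3-[(tert-butyldimethylsilyl)oxy]-4-{(2S)-3-[(tert-butyldiphenylsilyl)oxy]-1-hydroxy-1-[(3aS,7aS)-4,4,7a-trimethyl-3a,4,5,6,7,7a-hexahydro-3H-inden-1-yl]propan-2-yl}oxolan-2-one (both carbinol epimers), via alkenylchromium dichloride 22 (not isolated)
Conditions: CrCl2 (4 equiv), NiCl2 (2 mol %), DMF, rt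
Reagents that add atoms: none
Why: Nozaki–Hiyama–Kishi coupling: nickel-catalysed formation of alkenylchromium 22 and its chemoselective, non-basic addition to the aldehyde in the presence of the lactone; the new carbinol centre forms without control and is removed in step 12.

Step 12
Reactants: 23 allylic alcohol (both carbinol epimers)
Product: 24 (3R,4R)-3-[(tert-butyldimethylsilyl)oxy]-4-{(2S)-3-[(tert-butyldiphenylsilyl)oxy]-1-oxo-1-[(3aS,7aS)-4,4,7a-trimethyl-3a,4,5,6,7,7a-hexahydro-3H-inden-1-yl]propan-2-yl}oxolan-2-one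
Conditions: Dess–Martin periodinane (1.5 equiv), NaHCO3, CH2Cl2, rt
Reagents that add atoms: none
Why: Dess–Martin oxidation of the allylic alcohol to the enone under buffered conditions removes the uncontrolled carbinol centre and should not epimerise the α-stereocentre.

Step 13
Reactants: 24 enone
Product: 25 (3R,4R)-3-[(tert-butyldimethylsilyl)oxy]-4-{(2S)-3-[(tert-butyldiphenylsilyl)oxy]-1-oxo-1-[(1S,3aS,7aS)-4,4,7a-trimethyloctahydro-1H-inden-1-yl]propan-2-yl}oxolan-2-one
Conditions: H2 (1 atm), Pd/C (10 wt %), EtOAc, rt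
Reagents that add atoms: none
Why: Heterogeneous hydrogenation of the enone C=C: hydrogen should be delivered to the face opposite the angular C-7a methyl and the axial C-4 methyl, as in the reduction of 16-en-20-one steroids, which sets C-1 with the acyl group cis to the angular methyl (also the more stable epimer).

Step 14
Reactants: 25 ketone
Product: 26 (3R,4R)-3-[(tert-butyldimethylsilyl)oxy]-4-{(2R)-1-[(tert-butyldiphenylsilyl)oxy]-3-[(1R,3aS,7aS)-4,4,7a-trimethyloctahydro-1H-inden-1-yl]but-3-en-2-yl}oxolan-2-one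
Conditions: Zn, CH2Br2, TiCl4, THF, 0 °C (reagent pre-formed); then 25, CH2Cl2, rt
Reagents that add atoms: dibromomethane, BrCBr
Why: Takai–Lombardo methylenation: the non-basic zinc–titanium methylene reagent should olefinate the hindered, epimerisable ketone without reacting with the lactone or causing β-elimination; no stereocentre is formed.

Step 15
Reactants: 26 bis-silyl ether
Product: 27 (3R,4R)-3-hydroxy-4-{(2R)-1-hydroxy-3-[(1R,3aS,7aS)-4,4,7a-trimethyloctahydro-1H-inden-1-yl]but-3-en-2-yl}oxolan-2-one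
Conditions: HF·pyridine, pyridine, THF, 0 °C → rt
Reagents that add atoms: none
Why: Fluoride-promoted desilylation removes both silyl ethers under buffered conditions that should leave lactone and alkene intact.

Step 16
Reactants: 27 diol
Product: 28 (2R)-2-[(3R,4R)-4-hydroxy-5-oxooxolan-3-yl]-3-[(1R,3aS,7aS)-4,4,7a-trimethyloctahydro-1H-inden-1-yl]but-3-en-1-yl acetate
Conditions: AcCl (1.1 equiv), 2,4,6-collidine, CH2Cl2, −78 °C
Reagents that add atoms: acetyl chloride, CC(=O)Cl
Why: Chemoselective acylation: at low temperature with a hindered pyridine base the primary hydroxyl should be acetylated much faster than the hindered, hydrogen-bonded α-hydroxy lactone.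

**Compound list**

1 | (2E)-but-2-ene-1,4-diol | OC/C=C/CO | starting material
2 | (2E)-4-[(tert-butyldiphenylsilyl)oxy]but-2-en-1-ol | OC/C=C/CO[Si](c1ccccc1)(c1ccccc1)C(C)(C)C | intermediate
3 | 2-[(4R)-2,2-dimethyl-5-oxo-1,3-dioxolan-4-yl]acetic acid | CC1(C)O[C@H](CC(=O)O)C(=O)O1 | starting material
4 | (2E)-4-[(tert-butyldiphenylsilyl)oxy]but-2-en-1-yl 2-[(4R)-2,2-dimethyl-5-oxo-1,3-dioxolan-4-yl]acetate | CC1(C)O[C@H](CC(=O)OC/C=C/CO[Si](c2ccccc2)(c2ccccc2)C(C)(C)C)C(=O)O1 | intermediate
5 | 4-{(2E)-4-[(tert-butyldiphenylsilyl)oxy]but-2-en-1-yl} 1-methyl (2R)-2-hydroxybutanedioate | COC(=O)[C@H](O)CC(=O)OC/C=C/CO[Si](c1ccccc1)(c1ccccc1)C(C)(C)C | intermediate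
6 | dilithium alkoxide (Z)-enolate of 5 (enolate of the allylic ester, alkoxide at the (R) carbinol) | [Li+].[Li+].COC(=O)[C@H]([O-])/C=C(\[O-])OC/C=C/CO[Si](c1ccccc1)(c1ccccc1)C(C)(C)C | intermediate
7 | (2S,3S)-3-{[(tert-butyldiphenylsilyl)oxy]methyl}-2-[(1R)-1-hydroxy-2-methoxy-2-oxoethyl]pent-4-enoic acid | C=C[C@H](CO[Si](c1ccccc1)(c1ccccc1)C(C)(C)C)[C@H](C(=O)O)[C@@H](O)C(=O)OC | intermediate
8 | mixed anhydride of acid 7 with isobutyl hydrogen carbonate | C=C[C@H](CO[Si](c1ccccc1)(c1ccccc1)C(C)(C)C)[C@H](C(=O)OC(=O)OCC(C)C)[C@@H](O)C(=O)OC | intermediate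
9 | methyl (2R,3R,4S)-4-{[(tert-butyldiphenylsilyl)oxy]methyl}-2-hydroxy-3-(hydroxymethyl)hex-5-enoate | C=C[C@H](CO[Si](c1ccccc1)(c1ccccc1)C(C)(C)C)[C@H](CO)[C@@H](O)C(=O)OC | intermediate
10 | (3R,4R)-4-{(2S)-1-[(tert-butyldiphenylsilyl)oxy]but-3-en-2-yl}-3-hydroxyoxolan-2-one | C=C[C@H](CO[Si](c1ccccc1)(c1ccccc1)C(C)(C)C)[C@@H]1COC(=O)[C@@H]1O | intermediate
11 | (3R,4R)-3-[(tert-butyldimethylsilyl)oxy]-4-{(2S)-1-[(tert-butyldiphenylsilyl)oxy]but-3-en-2-yl}oxolan-2-one | C=C[C@H](CO[Si](c1ccccc1)(c1ccccc1)C(C)(C)C)[C@@H]1COC(=O)[C@@H]1O[Si](C)(C)C(C)(C)C | intermediate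
12 | secondary ozonide of 11 (3-substituted 1,2,4-trioxolane, both ring epimers) | O1OC(OC1)[C@H](CO[Si](c2ccccc2)(c2ccccc2)C(C)(C)C)[C@@H]2COC(=O)[C@@H]2O[Si](C)(C)C(C)(C)C | intermediate
13 | (2S)-2-{(3R,4R)-4-[(tert-butyldimethylsilyl)oxy]-5-oxooxolan-3-yl}-3-[(tert-butyldiphenylsilyl)oxy]propanal | O=C[C@H](CO[Si](c1ccccc1)(c1ccccc1)C(C)(C)C)[C@@H]1COC(=O)[C@@H]1O[Si](C)(C)C(C)(C)C | intermediate
14 | 2-methylcyclopent-2-en-1-one | CC1=CCCC1=O | starting material
15 | isopropenylmagnesium bromide (prop-1-en-2-ylmagnesium bromide) | CC(=C)[Mg]Br | starting material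
16 | allyl iodide (3-iodoprop-1-ene) | C=CCI | starting material
17 | bromo{[(3S)-2-methyl-3-(prop-1-en-2-yl)cyclopent-1-en-1-yl]oxy}magnesium | CC1=C(O[Mg]Br)CC[C@H]1C(C)=C | intermediate
18 | (2S,3S)-2-methyl-2-(prop-2-en-1-yl)-3-(prop-1-en-2-yl)cyclopentan-1-one | O=C1CC[C@@H](C(C)=C)[C@@]1(CC=C)C | intermediate
19 | (3aS,7aS)-4,4,7a-trimethyloctahydro-1H-inden-1-one | O=C1CC[C@H]2C(C)(C)CCC[C@]12C | intermediate
20 | potassium (3aS,7aS)-4,4,7a-trimethyl-3a,4,5,6,7,7a-hexahydro-3H-inden-1-olate | [K+].[O-]C1=CC[C@H]2C(C)(C)CCC[C@]12C | intermediate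
21 | (3aS,7aS)-4,4,7a-trimethyl-3a,4,5,6,7,7a-hexahydro-3H-inden-1-yl trifluoromethanesulfonate | O=S(=O)(OC1=CC[C@H]2C(C)(C)CCC[C@]12C)C(F)(F)F | intermediate
22 | dichloro[(3aS,7aS)-4,4,7a-trimethyl-3a,4,5,6,7,7a-hexahydro-3H-inden-1-yl]chromium | Cl[Cr](Cl)C1=CC[C@H]2C(C)(C)CCC[C@]12C | intermediate
23 | (3R,4R)-3-[(tert-butyldimethylsilyl)oxy]-4-{(2S)-3-[(tert-butyldiphenylsilyl)oxy]-1-hydroxy-1-[(3aS,7aS)-4,4,7a-trimethyl-3a,4,5,6,7,7a-hexahydro-3H-inden-1-yl]propan-2-yl}oxolan-2-one (both carbinol epimers) | OC(C1=CC[C@H]2C(C)(C)CCC[C@]12C)[C@H](CO[Si](c1ccccc1)(c1ccccc1)C(C)(C)C)[C@@H]1COC(=O)[C@@H]1O[Si](C)(C)C(C)(C)C | intermediate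
24 | (3R,4R)-3-[(tert-butyldimethylsilyl)oxy]-4-{(2S)-3-[(tert-butyldiphenylsilyl)oxy]-1-oxo-1-[(3aS,7aS)-4,4,7a-trimethyl-3a,4,5,6,7,7a-hexahydro-3H-inden-1-yl]propan-2-yl}oxolan-2-one | O=C(C1=CC[C@H]2C(C)(C)CCC[C@]12C)[C@H](CO[Si](c1ccccc1)(c1ccccc1)C(C)(C)C)[C@@H]1COC(=O)[C@@H]1O[Si](C)(C)C(C)(C)C | intermediate
25 | (3R,4R)-3-[(tert-butyldimethylsilyl)oxy]-4-{(2S)-3-[(tert-butyldiphenylsilyl)oxy]-1-oxo-1-[(1S,3aS,7aS)-4,4,7a-trimethyloctahydro-1H-inden-1-yl]propan-2-yl}oxolan-2-one | O=C([C@H]1CC[C@H]2C(C)(C)CCC[C@]12C)[C@H](CO[Si](c1ccccc1)(c1ccccc1)C(C)(C)C)[C@@H]1COC(=O)[C@@H]1O[Si](C)(C)C(C)(C)C | intermediate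
26 | (3R,4R)-3-[(tert-butyldimethylsilyl)oxy]-4-{(2R)-1-[(tert-butyldiphenylsilyl)oxy]-3-[(1R,3aS,7aS)-4,4,7a-trimethyloctahydro-1H-inden-1-yl]but-3-en-2-yl}oxolan-2-one | C=C([C@H]1CC[C@H]2C(C)(C)CCC[C@]12C)[C@H](CO[Si](c1ccccc1)(c1ccccc1)C(C)(C)C)[C@@H]1COC(=O)[C@@H]1O[Si](C)(C)C(C)(C)C | intermediate
27 | (3R,4R)-3-hydroxy-4-{(2R)-1-hydroxy-3-[(1R,3aS,7aS)-4,4,7a-trimethyloctahydro-1H-inden-1-yl]but-3-en-2-yl}oxolan-2-one | C=C([C@H]1CC[C@H]2C(C)(C)CCC[C@]12C)[C@H](CO)[C@@H]1COC(=O)[C@@H]1O | intermediate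
28 | (2R)-2-[(3R,4R)-4-hydroxy-5-oxooxolan-3-yl]-3-[(1R,3aS,7aS)-4,4,7a-trimethyloctahydro-1H-inden-1-yl]but-3-en-1-yl acetate | C=C([C@H]1CC[C@H]2C(C)(C)CCC[C@]12C)[C@H](COC(C)=O)[C@@H]1COC(=O)[C@@H]1O | target

**Step count and risks**

Total step count: 16. Longest linear sequence: 13 steps (steps 1–7, then 11–16); the hydrindane branch (steps 8–10) joins at step 11.

Steps most likely to fail:

Step 9 (Proposed new method). The tertiary radical may be reduced or the alkene isomerised before the slow 6-endo closure onto an unactivated alkene, or hydrogen-atom transfer may begin at the allyl group. The fallback uses known chemistry and sets out from enone 14. After the same conjugate addition, enolate 17 is trapped with methyl 2-(bromomethyl)acrylate to give methyl 2-{[(1S,5S)-1-methyl-2-oxo-5-(prop-1-en-2-yl)cyclopentyl]methyl}prop-2-enoate F1. Fe(acac)3 and PhSiH3 in EtOH then effect the known intramolecular 6-endo reductive olefin coupling onto the acrylate β-carbon and give methyl (3aS,7aS)-4,4,7a-trimethyl-1-oxooctahydro-1H-indene-6-carboxylate F2. LiOH gives (3aS,7aS)-4,4,7a-trimethyl-1-oxooctahydro-1H-indene-6-carboxylic acid F3, and N-hydroxyphthalimide with N,N'-diisopropylcarbodiimide gives 1,3-dioxoisoindolin-2-yl (3aS,7aS)-4,4,7a-trimethyl-1-oxooctahydro-1H-indene-6-carboxylate F4. Nickel-catalysed reductive decarboxylation (NiCl2·6H2O, 4,4'-di-tert-butyl-2,2'-bipyridine, Zn, PhSiH3) removes the activating group, and the route is rejoined at 19.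

Step 14. Methylenation of the doubly α-branched ketone may be slow, with enolisation and epimerisation at the α-carbon or β-elimination of the silyloxy group under the Lewis-acidic conditions. The fallback sets out from ketone 25. Me3SiCH2Li premixed with anhydrous CeCl3 (THF, −78 °C) should add to the ketone much faster than to the lactone and without enolisation, giving the tertiary β-hydroxysilane of 25 (both carbinol epimers) F5. HF·pyridine then brings about the acid-promoted Peterson elimination and removes both silyl ethers in the same operation, so the route is rejoined at diol 27.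

Step 8. Enantioselectivity or conversion may be poor in the copper-catalysed addition of an alkenyl Grignard reagent to the α-methyl enone, and O-allylation may compete with C-allylation of the magnesium enolate. The fallback sets out from 14. Rhodium-catalysed asymmetric 1,4-addition (Hayashi–Miyaura reaction; [Rh(cod)Cl]2, the BINAP enantiomer giving the required configuration, KOH, dioxane/H2O) of potassium isopropenyltrifluoroborate gives (3R)-2-methyl-3-(prop-1-en-2-yl)cyclopentan-1-one F6 (C-2 epimers; same spatial arrangement at C-3 as in 18). TMSCl, NaI and Et3N in MeCN give the more substituted silyl enol ether trimethyl{[(3S)-2-methyl-3-(prop-1-en-2-yl)cyclopent-1-en-1-yl]oxy}silane F7. MeLi followed by allyl iodide 16 regenerates the enolate regiospecifically, and the route is rejoined at 18.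

**Further compounds**

F1 | step 9 | methyl 2-{[(1S,5S)-1-methyl-2-oxo-5-(prop-1-en-2-yl)cyclopentyl]methyl}prop-2-enoate | O=C1CC[C@@H](C(C)=C)[C@@]1(CC(=C)C(=O)OC)C
F2 | step 9 | methyl (3aS,7aS)-4,4,7a-trimethyl-1-oxooctahydro-1H-indene-6-carboxylate (both C-6 epimers) | O=C1CC[C@H]2C(C)(C)CC(C(=O)OC)C[C@]12C
F3 | step 9 | (3aS,7aS)-4,4,7a-trimethyl-1-oxooctahydro-1H-indene-6-carboxylic acid (both C-6 epimers) | O=C1CC[C@H]2C(C)(C)CC(C(=O)O)C[C@]12C
F4 | step 9 | 1,3-dioxoisoindolin-2-yl (3aS,7aS)-4,4,7a-trimethyl-1-oxooctahydro-1H-indene-6-carboxylate (both C-6 epimers) | O=C1CC[C@H]2C(C)(C)CC(C(=O)ON3C(=O)c4ccccc4C3=O)C[C@]12C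
F5 | step 14 | tertiary β-hydroxysilane from addition of Me3SiCH2 to the ketone carbon of 25 (both carbinol epimers, other centres as in 25) | C[Si](C)(C)CC(O)([C@H]1CC[C@H]2C(C)(C)CCC[C@]12C)[C@H](CO[Si](c1ccccc1)(c1ccccc1)C(C)(C)C)[C@@H]1COC(=O)[C@@H]1O[Si](C)(C)C(C)(C)C
F6 | step 8 | (3R)-2-methyl-3-(prop-1-en-2-yl)cyclopentan-1-one (C-2 epimers) | O=C1CC[C@@H](C(C)=C)C1C
F7 | step 8 | trimethyl{[(3S)-2-methyl-3-(prop-1-en-2-yl)cyclopent-1-en-1-yl]oxy}silane | CC1=C(O[Si](C)(C)C)CC[C@H]1C(C)=C
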